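**Retrosynthetic overview**
1. Target ⇐ chemoselective reductive removal of an Oppolzer sultam from the C3 acyl group (C3–C(=O)N → C3–CH2OH); the side-chain methyl ester is left alone.
2. Dihydrobenzofuran ring ⇐ one-flask oxidative β-5 (C8–C5') radical cross-coupling of an N-sinapoyl sultam with methyl dihydroferulate, then 5-exo addition of the guaiacyl phenol to the p-quinone methide. C3 is set by the auxiliary in the C–C coupling, C2 by trans ring closure.
3. N-Sinapoyl sultam ⇐ Heck coupling of N-acryloyl sultam with 4-bromo-2,6-dimethoxyphenol; N-acryloyl sultam ⇐ (1R)-(+)-camphorsultam + acryloyl chloride.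
4. Ring order: both benzene rings are bought; the furan ring is the only ring formed (C3–C3a bond first, then O1–C2).

Assumption: the sultam steers the radical coupling in its usual non-chelated sense, which for the (2S)-sultam means attack on the Cα-si face and the (2S,3S)-imide. This sense is recalled from the general sultam model, not established for this coupling; both sultam antipodes are sold, and the trans-diastereomers of 9 are separable, so the final product is one enantiomer.

**Step 1**
Reactants: 1 (1R)-(+)-2,10-camphorsultam [(2S)-bornane-10,2-sultam]; 2 acryloyl chloride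
Product: 4 N-acryloyl-(2S)-bornane-10,2-sultam, via sodium sultamide 3 (not isolated)
Conditions: NaH (1.1 equiv), toluene, rt, 1 h; then 2 (1.2 equiv), CuCl (cat.), 0 °C → rt
Reagents that add atoms: none
Why: N-acylation of the sultam sodium salt by an acid chloride (standard preparation of N-enoyl sultams); no stereocenter is touched.

**Step 2**
Reactants: 4 N-acryloyl-(2S)-bornane-10,2-sultam; 5 4-bromo-2,6-dimethoxyphenol
Product: 6 N-[(E)-3-(4-hydroxy-3,5-dimethoxyphenyl)prop-2-enoyl]-(2S)-bornane-10,2-sultam (N-sinapoyl sultam)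
Conditions: Pd(OAc)2 (5 mol%), P(o-tol)3 (10 mol%), Et3N (3 equiv), DMF, 90 °C
Reagents that add atoms: none
Why: Mizoroki–Heck arylation of the terminal acrylimide carbon; syn-insertion then syn-β-hydride elimination gives only the E-enoyl sultam, and free 4-bromophenols are competent Heck partners with P(o-tol)3.

**Step 3**
Reactants: 6 N-sinapoyl-(2S)-bornane-10,2-sultam; 7 methyl 3-(4-hydroxy-3-methoxyphenyl)propanoate (methyl dihydroferulate)
Product: 9 methyl 3-[(2S,3S)-3-{[(2S)-bornane-10,2-sultam-N-yl]carbonyl}-2-(4-hydroxy-3,5-dimethoxyphenyl)-7-methoxy-2,3-dihydro-1-benzofuran-5-yl]propanoate (2,3-trans), via quinone methide 8 (not isolated)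
Conditions: Ag2O (1.5 equiv), 7 (3 equiv, excess recovered), 6 added over 6 h, CH2Cl2, 0 °C → rt, dark; minor trans-diastereomer removed by chromatography/crystallisation
Reagents that add atoms: none
Why: Proposed new method: Ag2O takes one electron from each phenol; the sinapoyl radical (spin at C8, α to the imide carbonyl) and the 4-alkylguaiacoxyl radical of 7 (spin at C5) combine C8–C5 as in the β-5 coupling of lignan biosynthesis, the sultam (C=O anti to SO2, s-cis enoyl) leaving the Cα-si face open so that C3 forms S; tautomerisation gives quinone methide 8, whose phenol adds 5-exo to C7 anti to the acyl group to give the 2,3-trans ring with C2 S; the closest known reaction types are the sultam-controlled oxidative β-5 homodimerisation of ferulic acid imides and the Ag2O or peroxidase β-5 cross-coupling of monolignols with saturated 4-alkylguaiacols, merged here into one auxiliary-controlled cross-coupling.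

**Step 4**
Reactants: 9 (2S,3S)-N-acyl sultam
Product: 11 methyl 3-[(2S,3R)-2-(4-hydroxy-3,5-dimethoxyphenyl)-3-(hydroxymethyl)-7-methoxy-2,3-dihydro-1-benzofuran-5-yl]propanoate (CNP0362206.1), via aldehyde 10 (not isolated)
Conditions: NaBH4 (4 equiv), THF/H2O 4:1, 0 °C → rt
Reagents that add atoms: none
Why: Chemoselective borohydride reduction of the activated N-acylsulfonamide carbonyl (reductive auxiliary cleavage through the aldehyde) in preference to the unactivated methyl ester; no bond to C2 or C3 is broken, so the geometry is retained (the C3 descriptor changes from S to R only through CIP priorities).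

**Compound list**
1 | (1R)-(+)-2,10-camphorsultam, (2S)-bornane-10,2-sultam | CC1(C)[C@H]2CC[C@@]13CS(=O)(=O)N[C@H]3C2 | starting material
2 | acryloyl chloride | C=CC(=O)Cl | starting material
3 | sodium salt of 1 (sodium sultamide) | [Na+].[N-]1[C@H]2C[C@@H]3CC[C@@]2(CS1(=O)=O)C3(C)C | intermediate (not isolated)
4 | N-acryloyl-(2S)-bornane-10,2-sultam | C=CC(=O)N1[C@H]2C[C@@H]3CC[C@@]2(CS1(=O)=O)C3(C)C | intermediate
5 | 4-bromo-2,6-dimethoxyphenol | COc1cc(Br)cc(OC)c1O | starting material
6 | N-[(E)-sinapoyl]-(2S)-bornane-10,2-sultam | COc1cc(/C=C/C(=O)N2[C@H]3C[C@@H]4CC[C@@]3(CS2(=O)=O)C4(C)C)cc(OC)c1O | intermediate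
7 | methyl 3-(4-hydroxy-3-methoxyphenyl)propanoate (methyl dihydroferulate) | COC(=O)CCc1ccc(O)c(OC)c1 | starting material
8 | β-5-coupled p-quinone methide (C8 R; syringyl ring as 2,6-dimethoxy-4-alkylidenecyclohexa-2,5-dienone, guaiacyl ring rearomatised with free OH) | COC(=O)CCc1cc(OC)c(O)c(c1)[C@H](C(=O)N2[C@H]3C[C@@H]4CC[C@@]3(CS2(=O)=O)C4(C)C)C=C5C=C(OC)C(=O)C(OC)=C5 | intermediate (not isolated)
9 | methyl 3-[(2S,3S)-3-{[(2S)-bornane-10,2-sultam-N-yl]carbonyl}-2-(4-hydroxy-3,5-dimethoxyphenyl)-7-methoxy-2,3-dihydro-1-benzofuran-5-yl]propanoate (trans) | COC(=O)CCc1cc(OC)c2c(c1)[C@H](C(=O)N3[C@H]4C[C@@H]5CC[C@@]4(CS3(=O)=O)C5(C)C)[C@@H](c6cc(OC)c(O)c(OC)c6)O2 | intermediate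
10 | methyl 3-[(2S,3S)-3-formyl-2-(4-hydroxy-3,5-dimethoxyphenyl)-7-methoxy-2,3-dihydro-1-benzofuran-5-yl]propanoate | COC(=O)CCc1cc(OC)c2c(c1)[C@H](C=O)[C@@H](c3cc(OC)c(O)c(OC)c3)O2 | intermediate (not isolated)
11 | methyl 3-[(2S,3R)-2-(4-hydroxy-3,5-dimethoxyphenyl)-3-(hydroxymethyl)-7-methoxy-2,3-dihydro-1-benzofuran-5-yl]propanoate | COC(=O)CCc1cc(OC)c2c(c1)[C@H](CO)[C@@H](c1cc(OC)c(O)c(OC)c1)O2 | target

**Totals**
Total steps: 4. Longest linear sequence: 4 (1 → 4 → 6 → 9 → 11).

**Steps most likely to fail**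

1. Step 3. The risks are homo-coupling (β–β dimers of 6, 5–5 and 4-O-5 dimers of 7), over-oxidation of 7 or of product 9, and a modest or reversed diastereofacial preference. The fallback sets out from 6 and comes back at 9. 6 is co-oxidised (Ag2O, CH2Cl2, slow addition) with bought methyl (E)-ferulate in place of 7. Its conjugated phenoxyl radical is closer in oxidation potential to that of 6, and the same β-5 coupling gives, through the acrylate quinone methide F1 (not isolated), the acrylate dihydrobenzofuran imide F2. Hydrogenation of the acrylate C=C only (H2 1 atm, 5% Pd/C, EtOAc, rt) then gives 9.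

2. Step 2. The risks are sluggish oxidative addition of the electron-rich bromophenol and base-induced oligomerisation or oxa-Michael addition of the acrylimide at 90 °C. The fallback sets out from 1 (as its sodium salt 3) and comes back at 6. 3 is acylated by chloroacetyl chloride to N-(chloroacetyl)-(2S)-bornane-10,2-sultam F3. Arbuzov reaction with triethyl phosphite (neat, 130 °C) gives N-(diethylphosphonoacetyl)-(2S)-bornane-10,2-sultam F4. Masamune–Roush Horner–Wadsworth–Emmons olefination of syringaldehyde (LiCl, i-Pr2NEt 2.5 equiv, MeCN, rt → 40 °C) gives 6.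

3. Step 4. The risks are slow reduction of the hindered imide, partial loss of the methyl ester, and base-induced β-elimination (ring opening) at the acidic C3–H. The fallback sets out from 9 and comes back at 11. LiOH/H2O2 (THF/H2O, 0 °C; Na2SO3 quench) cleaves only the imide to the C3 carboxylic acid F5. BH3·SMe2 (THF, 0 °C → rt) then reduces the acid but not the methyl ester, giving 11.

**Further compounds**
F1 | step 3 | acrylate p-quinone methide from 6 and methyl ferulate (not isolated) | COC(=O)/C=C/c1cc(OC)c(O)c(c1)[C@H](C(=O)N2[C@H]3C[C@@H]4CC[C@@]3(CS2(=O)=O)C4(C)C)C=C5C=C(OC)C(=O)C(OC)=C5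
F2 | step 3 | methyl (E)-3-[(2S,3S)-3-{[(2S)-bornane-10,2-sultam-N-yl]carbonyl}-2-(4-hydroxy-3,5-dimethoxyphenyl)-7-methoxy-2,3-dihydro-1-benzofuran-5-yl]prop-2-enoate | COC(=O)/C=C/c1cc(OC)c2c(c1)[C@H](C(=O)N3[C@H]4C[C@@H]5CC[C@@]4(CS3(=O)=O)C5(C)C)[C@@H](c6cc(OC)c(O)c(OC)c6)O2
F3 | step 2 | N-(chloroacetyl)-(2S)-bornane-10,2-sultam | ClCC(=O)N1[C@H]2C[C@@H]3CC[C@@]2(CS1(=O)=O)C3(C)C
F4 | step 2 | N-(diethylphosphonoacetyl)-(2S)-bornane-10,2-sultam | CCOP(=O)(OCC)CC(=O)N1[C@H]2C[C@@H]3CC[C@@]2(CS1(=O)=O)C3(C)C
F5 | step 4 | (2S,3S)-2-(4-hydroxy-3,5-dimethoxyphenyl)-7-methoxy-5-(3-methoxy-3-oxopropyl)-2,3-dihydro-1-benzofuran-3-carboxylic acid | COC(=O)CCc1cc(OC)c2c(c1)[C@H](C(=O)O)[C@@H](c3cc(OC)c(O)c(OC)c3)O2
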